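The pyranone ring is cut at O1–C2 and at C4–C4a. This leaves 3,5-dimethoxyphenol and the C2–C3–C4 unit on the benzocyclobutene. The unit is stored as a spiro-β-lactone, a strained ring absent from the target, in which C2 is an alkylating and C4 an acylating carbon. In one flask the phenoxide opens the lactone at C2. The carboxylate set free is activated with TFAA and acylates the ortho carbon C4a, a formal [3+3] annulation with loss of water. It exploits the 1,3-relation of C2 and C4 across spiro carbon C3, the ortho pair O1/C4a and the symmetry of phenol ring A. C3 is set earlier by desymmetrising a benzocyclobutene malonate.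

Key step: step 7

Numbering: chromanone numbering is used for the target (O1, C2, spiro C3, C4 = carbonyl, C4a, C8a; ring A is its benzene ring). Bicyclo[4.2.0]octatriene numbering is used for the benzocyclobutene (C7 quaternary, C8 = CH2, methoxy groups on C4 and C5, C5 next to the fusion carbon C6 that bears C7).

Assumption: the sense of induction of the zinc catalyst on malonate 6 cannot be predicted safely. Both ligand enantiomers are available, and the one that delivers hydride to the pro-R ester is used.

Step 1
Reactants: 1 2-(2,3-dimethoxyphenyl)acetic acid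
Product: 3 methyl 2-(6-bromo-2,3-dimethoxyphenyl)acetate, via bromo acid 2 (not isolated)
Conditions: Br2 (1.05 equiv), MeOH, 0 °C to rt; then reflux
Reagents that add atoms: bromine, BrBr; methanol, CO
Why: Electrophilic aromatic bromination should go para to the coplanar 3-methoxy group (C6), because the flanked 2-methoxy group is twisted out of conjugation, and the HBr released then catalyses Fischer esterification of the arylacetic acid in the methanol solvent.

Step 2
Reactants: 3 methyl 2-(6-bromo-2,3-dimethoxyphenyl)acetate
Product: 5 dimethyl 2-(6-bromo-2,3-dimethoxyphenyl)-2-methylmalonate, via sodium malonate enolate 4 (not isolated)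
Conditions: NaH (3 equiv), (MeO)2CO, THF, reflux; then MeI, rt
Reagents that add atoms: dimethyl carbonate, COC(=O)OC; iodomethane, CI
Why: Claisen-type C-acylation of the arylacetate enolate with dimethyl carbonate is driven by formation of the stabilised enolate 4, and its malonic ester alkylation with the small electrophile MeI builds the prochiral quaternary carbon.

Step 3
Reactants: 5 dimethyl 2-(6-bromo-2,3-dimethoxyphenyl)-2-methylmalonate
Product: 6 dimethyl 4,5-dimethoxybicyclo[4.2.0]octa-1,3,5-triene-7,7-dicarboxylate
Conditions: Pd(OAc)2 (10 mol %), P(t-Bu)3·HBF4 (20 mol %), K2CO3, DMF, 140 °C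
Reagents that add atoms: none
Why: This is an intramolecular palladium-catalysed C(sp3)–H arylation of a methyl group on a quaternary benzylic carbon (oxidative addition of C–Br to zerovalent palladium, carbonate-assisted concerted metalation–deprotonation to a five-membered palladacycle, reductive elimination to the four-membered ring), a reaction type shown for 2-(2-bromoaryl)-2-methylmalonates, and the methoxy group on the second ortho carbon blocks the 1,4-palladium shift that could give a regioisomer.

Step 4
Reactants: 6 dimethyl 4,5-dimethoxybicyclo[4.2.0]octa-1,3,5-triene-7,7-dicarboxylate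
Product: 8 methyl (7S)-7-(hydroxymethyl)-4,5-dimethoxybicyclo[4.2.0]octa-1,3,5-triene-7-carboxylate, via trimethoxysilyl ether 7 (not isolated)
Conditions: Et2Zn (10 mol %), ProPhenol-type tetradentate amino alcohol–phenol ligand (5 mol %), (MeO)3SiH (3 equiv), toluene, 0 °C; then MeOH, K2CO3 (cat.)
Reagents that add atoms: none
Why: In this catalytic reductive desymmetrisation of a 2,2-disubstituted malonic ester by asymmetric hydrosilylation, the chiral catalyst made from Et2Zn and the ligand binds the malonate, tells the methoxy-flanked aryl edge from the CH2 edge of the four-membered ring and delivers hydride only to the pro-R ester, which sets C7 as S, while silyl ether 7 no longer chelates and should not be reduced further.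

Step 5
Reactants: 8 methyl (7S)-7-(hydroxymethyl)-4,5-dimethoxybicyclo[4.2.0]octa-1,3,5-triene-7-carboxylate
Product: 10 (7S)-7-(hydroxymethyl)-4,5-dimethoxybicyclo[4.2.0]octa-1,3,5-triene-7-carboxylic acid, via lithium carboxylate 9 (not isolated)
Conditions: LiOH, THF/MeOH/H2O, 50 °C; then 1 M HCl, 0 °C
Reagents that add atoms: lithium hydroxide, [Li+].[OH-]
Why: Saponification of the methyl ester leaves the quaternary centre intact, since it cannot epimerise and retro-aldol loss of formaldehyde would need a strained exocyclic enolate on the four-membered ring.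

Step 6
Reactants: 10 (7S)-7-(hydroxymethyl)-4,5-dimethoxybicyclo[4.2.0]octa-1,3,5-triene-7-carboxylic acid
Product: 12 (7S)-4,5-dimethoxyspiro[bicyclo[4.2.0]octa-1,3,5-triene-7,3'-oxetan]-2'-one, via mixed sulfonic anhydride 11 (not isolated)
Conditions: PhSO2Cl (2 equiv), pyridine, 0 °C
Reagents that add atoms: none
Why: In this β-lactonisation by carboxyl activation (sulfonyl chloride–pyridine method) the neighbouring primary alcohol traps anhydride 11 in a 4-exo-trig closure helped by the gem-disubstituent effect, and sulfonylation of the alcohol instead would lead to the same lactone by 4-exo-tet closure, so C7 is untouched either way.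

Step 7
Reactants: 12 (7S)-4,5-dimethoxyspiro[bicyclo[4.2.0]octa-1,3,5-triene-7,3'-oxetan]-2'-one; 13 3,5-dimethoxyphenol
Product: 17 (3S)-4',5,5',7-tetramethoxyspiro[chromane-3,7'-bicyclo[4.2.0]octa-1',3',5'-trien]-4-one (CNP0192565.1), via caesium phenoxide 14 (not isolated), via caesium carboxylate 15 (not isolated), via mixed trifluoroacetic anhydride 16 (not isolated)
Conditions: 13 (2 equiv), Cs2CO3 (2 equiv), 4 Å MS, MeCN, 50 °C, slow addition of 12; then CH2Cl2, trifluoroacetic anhydride (TFAA, 8 equiv), 0 °C to rt
Reagents that add atoms: none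
Why: Caesium phenoxide 14 attacks the lactone CH2 (C2) from the rear of the C–O bond (SN2, alkyl–oxygen fission driven by release of the four-ring strain), which makes O1–C2 and carboxylate 15. Attack at the lactone carbonyl is not a sink, because the alkoxide of a β-hydroxy aryl ester is known to fall back to β-lactone plus phenoxide, so the material should drain into 15. TFAA converts 15 into mixed anhydride 16, whose acyl carbon C4 is attacked by the ortho carbon C4a of the phloroglucinol-type ether (intramolecular Friedel–Crafts acylation, 6-exo-trig), which closes the pyranone ring. The closest known reaction types are the opening of β-propiolactone or pivalolactone by phenoxides to 3-aryloxypropanoic acids and the TFAA cyclisation of such acids to chroman-4-ones, here run in one flask as a formal [3+3] annulation. No stereocentre is made: none of the four bonds at C3 is broken and C3 bears no hydrogen, so the S configuration of 12 is carried into 17. The step needs O- over C-alkylation and phenoxide over carboxylate as the nucleophile (caesium salt in MeCN, excess 14, slow addition of 12), needs no regiocontrol in the acylation because the two ortho carbons of the symmetric aryl ether are equivalent and the para carbon cannot reach C4, and is protected from decarbonylation because that would give a strained benzocyclobutenyl cation.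

Compound list
1 | 2-(2,3-dimethoxyphenyl)acetic acid | COc1cccc(CC(=O)O)c1OC | starting material
2 | 2-(6-bromo-2,3-dimethoxyphenyl)acetic acid (not isolated) | COc1ccc(Br)c(CC(=O)O)c1OC | intermediate
3 | methyl 2-(6-bromo-2,3-dimethoxyphenyl)acetate | COC(=O)Cc1c(Br)ccc(OC)c1OC | intermediate
4 | sodium enolate of dimethyl 2-(6-bromo-2,3-dimethoxyphenyl)malonate (not isolated) | COC(=O)C(=C([O-])OC)c1c(Br)ccc(OC)c1OC.[Na+] | intermediate
5 | dimethyl 2-(6-bromo-2,3-dimethoxyphenyl)-2-methylmalonate | COC(=O)C(C)(C(=O)OC)c1c(Br)ccc(OC)c1OC | intermediate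
6 | dimethyl 4,5-dimethoxybicyclo[4.2.0]octa-1,3,5-triene-7,7-dicarboxylate | COC(=O)C1(C(=O)OC)Cc2ccc(OC)c(OC)c21 | intermediate
7 | methyl (7S)-4,5-dimethoxy-7-[(trimethoxysilyloxy)methyl]bicyclo[4.2.0]octa-1,3,5-triene-7-carboxylate (not isolated) | CO[Si](OC)(OC)OC[C@@]1(Cc2ccc(OC)c(OC)c21)C(=O)OC | intermediate
8 | methyl (7S)-7-(hydroxymethyl)-4,5-dimethoxybicyclo[4.2.0]octa-1,3,5-triene-7-carboxylate | OC[C@@]1(Cc2ccc(OC)c(OC)c21)C(=O)OC | intermediate
9 | lithium (7S)-7-(hydroxymethyl)-4,5-dimethoxybicyclo[4.2.0]octa-1,3,5-triene-7-carboxylate (not isolated) | OC[C@@]1(Cc2ccc(OC)c(OC)c21)C(=O)[O-].[Li+] | intermediate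
10 | (7S)-7-(hydroxymethyl)-4,5-dimethoxybicyclo[4.2.0]octa-1,3,5-triene-7-carboxylic acid | OC[C@@]1(Cc2ccc(OC)c(OC)c21)C(=O)O | intermediate
11 | mixed anhydride of acid 10 and benzenesulfonic acid, 7S (not isolated) | OC[C@@]1(Cc2ccc(OC)c(OC)c21)C(=O)OS(=O)(=O)c1ccccc1 | intermediate
12 | (7S)-4,5-dimethoxyspiro[bicyclo[4.2.0]octa-1,3,5-triene-7,3'-oxetan]-2'-one (spiro-β-lactone) | O=C1OC[C@@]12Cc3ccc(OC)c(OC)c32 | intermediate
13 | 3,5-dimethoxyphenol | COc1cc(O)cc(OC)c1 | starting material
14 | caesium 3,5-dimethoxyphenoxide (not isolated) | COc1cc([O-])cc(OC)c1.[Cs+] | intermediate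
15 | caesium (7S)-7-[(3,5-dimethoxyphenoxy)methyl]-4,5-dimethoxybicyclo[4.2.0]octa-1,3,5-triene-7-carboxylate (not isolated) | COc1cc(OC)cc(OC[C@@]2(Cc3ccc(OC)c(OC)c32)C(=O)[O-])c1.[Cs+] | intermediate
16 | mixed anhydride of the acid of 15 and trifluoroacetic acid, 7S (not isolated) | COc1cc(OC)cc(OC[C@@]2(Cc3ccc(OC)c(OC)c32)C(=O)OC(=O)C(F)(F)F)c1 | intermediate
17 | (3S)-4',5,5',7-tetramethoxyspiro[chromane-3,7'-bicyclo[4.2.0]octa-1',3',5'-trien]-4-one (CNP0192565.1) | COc1cc(OC)c2c(c1)OC[C@@]1(Cc3ccc(OC)c(OC)c31)C2=O | target

Total step count: 7. Longest linear sequence: 7 steps (1 to 17); phenol 13 enters in step 7.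

Steps most likely to fail

1. Step 7. The SN2 opening at the neopentyl-type C2 may be too slow. Carboxylate-initiated oligomerisation of the lactone, C-alkylation of the ambident phenoxide or hydrolysis by traces of water could then compete. The acylation may also lose carbon monoxide.
Fallback, from 12 back to 17: an ester tether makes the O-alkylation intramolecular and the acylation anionic. MgBr2·OEt2 in Et2O opens 12 at C2 to the (7R)-bromo acid F1. NBS in CH2Cl2 at low temperature converts 13 into 2-bromo-3,5-dimethoxyphenol F2. DCC and catalytic DMAP join the two to the aryl ester F3. n-BuLi in THF at −95 °C exchanges the aryl bromide faster than it touches the hindered ester or the neopentyl bromide and gives the aryllithium F4. The acyl group then moves from O1 to C4a (anionic Fries rearrangement induced by halogen–metal exchange). The lithium phenoxide F5 unmasked in this way closes O1–C2 by 6-exo-tet displacement of bromide on warming with DMPU. This should give 17, again with both bonds made in one operation.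

2. Step 4. The flat four-membered ring offers the catalyst only the difference between the methoxy-flanked aryl edge and the CH2 edge. Discrimination of the enantiotopic esters may therefore be poor, and over-reduction may set in.
Fallback, from 6 back to 10 or 8: hydrolytic enzymatic desymmetrisation followed by chemoselective reduction, which can use either sense of induction. Pig liver esterase in pH 7 phosphate buffer with DMSO as co-solvent hydrolyses one ester. If this gives the (7R)-half-ester F6, LiBH4 in THF reduces the ester of its lithium salt and leads directly to 10. If it gives the (7S)-half-ester F7, BH3·SMe2 reduces the free acid and leads to 8. The half-ester can be enriched by crystallisation before reduction.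

3. Step 3. Protodebromination, halide-induced dealkoxycarbonylation of the malonate at 140 °C or thermal electrocyclic opening of the product may outrun the C–H palladation.
Fallback, from 5 back to 8: ring closure and desymmetrisation change places. The palladation then runs on a mono-ester, and the stereocentre is set on an aryl/methyl malonate with a large size difference. The hydrosilylation of step 4 applied to 5 should give the acyclic (2S)-hydroxy ester F8. TIPSCl and imidazole protect it as the silyl ether F9. Pd(OAc)2, P(t-Bu)3·HBF4 and K2CO3 in DMF close the four-membered ring to the silyl ether F10. TBAF in THF releases 8.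

Further compounds
F1 | step 7 | (7R)-7-(bromomethyl)-4,5-dimethoxybicyclo[4.2.0]octa-1,3,5-triene-7-carboxylic acid | BrC[C@@]1(Cc2ccc(OC)c(OC)c21)C(=O)O
F2 | step 7 | 2-bromo-3,5-dimethoxyphenol | COc1cc(O)c(Br)c(OC)c1
F3 | step 7 | 2-bromo-3,5-dimethoxyphenyl (7R)-7-(bromomethyl)-4,5-dimethoxybicyclo[4.2.0]octa-1,3,5-triene-7-carboxylate | BrC[C@@]1(Cc2ccc(OC)c(OC)c21)C(=O)Oc1cc(OC)cc(OC)c1Br
F4 | step 7 | 2-lithio-3,5-dimethoxyphenyl (7R)-7-(bromomethyl)-4,5-dimethoxybicyclo[4.2.0]octa-1,3,5-triene-7-carboxylate | BrC[C@@]1(Cc2ccc(OC)c(OC)c21)C(=O)Oc1cc(OC)cc(OC)c1[Li]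
F5 | step 7 | lithium 2-{[(7R)-7-(bromomethyl)-4,5-dimethoxybicyclo[4.2.0]octa-1,3,5-trien-7-yl]carbonyl}-3,5-dimethoxyphenoxide | BrC[C@@]1(Cc2ccc(OC)c(OC)c21)C(=O)c1c([O-])cc(OC)cc1OC.[Li+]
F6 | step 4 | (7R)-4,5-dimethoxy-7-(methoxycarbonyl)bicyclo[4.2.0]octa-1,3,5-triene-7-carboxylic acid | COC(=O)[C@@]1(Cc2ccc(OC)c(OC)c21)C(=O)O
F7 | step 4 | (7S)-4,5-dimethoxy-7-(methoxycarbonyl)bicyclo[4.2.0]octa-1,3,5-triene-7-carboxylic acid | COC(=O)[C@]1(Cc2ccc(OC)c(OC)c21)C(=O)O
F8 | step 3 | methyl (2S)-2-(6-bromo-2,3-dimethoxyphenyl)-3-hydroxy-2-methylpropanoate | OC[C@@](c1c(Br)ccc(OC)c1OC)(C)C(=O)OC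
F9 | step 3 | methyl (2S)-2-(6-bromo-2,3-dimethoxyphenyl)-2-methyl-3-(triisopropylsilyloxy)propanoate | CC(C)[Si](OC[C@@](c1c(Br)ccc(OC)c1OC)(C)C(=O)OC)(C(C)C)C(C)C
F10 | step 3 | methyl (7S)-4,5-dimethoxy-7-[(triisopropylsilyloxy)methyl]bicyclo[4.2.0]octa-1,3,5-triene-7-carboxylate | CC(C)[Si](OC[C@@]1(Cc2ccc(OC)c(OC)c21)C(=O)OC)(C(C)C)C(C)C
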